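An easy step first: in a closed flask, whatever was charged and is not read as G or Z is still waiting somewhere, so I subtract and call that remainder R, in percent of the J charged, and follow one molecule of it.

| flask | J | remark | time |
|---|---|---|---|
| dusk | 0.47 M | run made earlier |  |
| dawn | 1.9 M | run made earlier |  |
| flask | 0.94 M |  | 25 min |

| run | time / min | G / % | Z / % |
|---|---|---|---|
| dusk | 1.00 | 11.6 | 0 |
| dusk | 3.00 | 31.8 | 0.2 |
| dusk | 5.00 | 45.3 | 0.9 |
| dusk | 8.00 | 58.9 | 2.5 |
| dusk | 12.0 | 68.2 | 4.5 |
| dusk | 15.0 | 73.3 | 4.9 |
| dawn | 1.00 | 12.7 | 0.4 |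
| dawn | 3.00 | 32.7 | 0.9 |
| dawn | 5.00 | 45.6 | 1.9 |
| dawn | 8.00 | 57.8 | 2.1 |
| dawn | 12.0 | 68.7 | 4.0 |
| dawn | 15.0 | 73.7 | 4.4 |

(readings scatter by 0.5 percentage points)



1. how much G the flask holds at 25 min, in percent of the J charged
2. how much Z the flask holds at 25 min, in percent of the J charged

The dawn charge is 4.04 times the dusk charge, yet at 15.0 min the runs read R as 21.8% and 21.9%, which is first-order behaviour, so I pool them for the flask, whose charge lies between.

In the first instants my molecule leaves R at 0.132 min⁻¹, and at 1.00 min Z reads 0% and 0.4%. In the middle, from 8.00 min to 15.0 min, where R falls from 39.4% to 21.8%, the readings put the net gain in Z at 0.134 of what leaves R, which I take as the chance that a leaving molecule ends up on Z. Towards the end, R stands at 27.3% at 12.0 min, and the leaving reads 0.0742 min⁻¹ with the scatter of its readings, slower than in the first instants: this λ is the tail constant, the chance per minute that a molecule still in R leaves it late in the run.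

My molecule therefore survives to 25 min with a chance of 0.476, so I expect R of 10.4% in the flask, and, counting no loss from Z, Z of 6.19% and G of 83.4%.

The forecast differs from my reckoning, with less G at 80% and more Z at 8%, taken down from its own integral since “Z seems to be flattening”.

The flask gives G 82.4% and Z 6.42%, and both forecast values stand within their margins.

    Z → G (k = 0.0200 min⁻¹)
    J → G (k = 0.140 min⁻¹)
    D → Z (k = 0.0280 min⁻¹)
    J ⇌ D (K = 1.00, k = 0.0560 min⁻¹)

R turns out to be J and D together, 3.56% and 7.58% in the flask at 25.0 min, a sum of 11.1% against my 10.4%. For the neighbour flask, the same flask left until 1.5 h, the tail constant gives a chance of 0.00803 of surviving the extra 65.0 min, so R of 0.0895%. That neighbour flask holds J 0.0615% and D 0.149%, a sum of 0.210%, its tail having run at a lower 0.0611 min⁻¹, beside G 96.7% and Z 3.09%.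

The data were generated by integration for substances that don't exist; scatter was added.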